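**Plan**

1. Ring labels: A is the hydroxylated benzo ring of the dibenzofuran (C1–C4a, C9b), B its second benzo ring (C5a–C9a), C the catechol-derived ring, D the para-phenylene ring.
2. Cuts: the two-carbon link between C7 (ring B) and ring C (McMurry closure of the 18-membered ring, then hydrogenation); the furan bond O5–C4a and the biaryl bond C9a–C9b (acid cascade of a quinol ketal, preceded by aryllithium addition to a quinone monoketal); the two-carbon link between C1 (ring A) and ring D (Wittig, hydrogenation); the ring C–O–ring D ether (SNAr).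
3. Enabling feature: in ring A the C3 hydroxyl is para to C9b and the furan oxygen O5 sits on the adjacent C4a. This is the footprint of an ortho-phenol that has added to an enone β-carbon of a 4-aryl-4-hydroxycyclohexa-2,5-dienone, followed by loss of water; the C1 arm is the alkyl group ortho to the carbonyl of the quinone monoketal.
4. Forward order: diaryl ether (rings C and D), then the bibenzyl arm on the ring A precursor, then dearomatization to the quinone monoketal, then ring B by 1,2-addition, then furan closure with rearomatization of ring A, then the macrocycle by C–C coupling, then deprotection.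
5. Stereochemistry: the target is achiral. The carbinol center of the quinol ketal is racemic and is destroyed on aromatization; alkene geometries are erased by hydrogenation.

Key step: step 10

Remark: isovanillin, 4-fluorobenzaldehyde, 2-hydroxy-5-methoxybenzaldehyde and 4-bromo-3-hydroxybenzaldehyde are taken as purchasable. Both future bridge carbons are carried as 1,3-dioxolanes so that the acid of step 10 also unveils the two formyl groups. The geometry of the alkenes in 9 and 20 is left undefined because both isomers converge on hydrogenation.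

**Route**

Step 1
Reactants: 1 3-hydroxy-4-methoxybenzaldehyde (isovanillin)
Product: 2 5-(1,3-dioxolan-2-yl)-2-methoxyphenol
Conditions: HOCH2CH2OH, TsOH·H2O (cat.), toluene, reflux (Dean–Stark)
Reagents that add atoms: ethylene glycol, OCCO
Why: Acid-catalyzed acetalization driven by azeotropic removal of water masks the formyl group as a base-stable 1,3-dioxolane and leaves the phenol free for the ether synthesis.

Step 2
Reactants: 2 5-(1,3-dioxolan-2-yl)-2-methoxyphenol; 3 4-fluorobenzaldehyde
Product: 4 4-[5-(1,3-dioxolan-2-yl)-2-methoxyphenoxy]benzaldehyde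
Conditions: K2CO3, DMF, 120 °C
Reagents that add atoms: none
Why: Nucleophilic aromatic substitution (SNAr) in which the phenoxide of 2 displaces fluoride para to the activating formyl group of 3, under conditions to which the dioxolane and the methyl ether are inert.

Step 3
Reactants: 5 2-hydroxy-5-methoxybenzaldehyde
Product: 6 2-(hydroxymethyl)-4-methoxyphenol
Conditions: NaBH4, MeOH, 0 °C
Reagents that add atoms: none
Why: NaBH4 reduction of an aryl aldehyde to the benzylic alcohol is chemoselective and leaves the phenol and the methyl ether untouched.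

Step 4
Reactants: 6 2-(hydroxymethyl)-4-methoxyphenol
Product: 7 [(2-hydroxy-5-methoxyphenyl)methyl]triphenylphosphonium bromide
Conditions: PPh3·HBr, MeCN, reflux
Reagents that add atoms: triphenylphosphine hydrobromide, Br.c1ccc(cc1)P(c1ccccc1)c1ccccc1
Why: Ortho-hydroxybenzyl alcohols are converted by PPh3·HBr into benzylphosphonium salts through acid-promoted ionization at the benzylic carbon and capture by the phosphine, a standard entry to these Wittig reagents.

Step 5
Reactants: 7 [(2-hydroxy-5-methoxyphenyl)methyl]triphenylphosphonium bromide; 4 4-[5-(1,3-dioxolan-2-yl)-2-methoxyphenoxy]benzaldehyde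
Product: 9 2-{2-[4-(5-(1,3-dioxolan-2-yl)-2-methoxyphenoxy)phenyl]ethenyl}-4-methoxyphenol (E/Z mixture), via potassium phenoxide ylide 8 (not isolated)
Conditions: KOt-Bu (2.2 equiv), THF, 0 °C; then 4, 0 °C to rt; aq. NH4Cl
Reagents that add atoms: none
Why: Wittig olefination in which two equivalents of base generate the phenoxide ylide 8 that condenses with the non-enolizable aldehyde 4; the E/Z composition is of no consequence because the alkene is saturated in step 6.

Step 6
Reactants: 9 2-{2-[4-(5-(1,3-dioxolan-2-yl)-2-methoxyphenoxy)phenyl]ethenyl}-4-methoxyphenol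
Product: 10 2-{2-[4-(5-(1,3-dioxolan-2-yl)-2-methoxyphenoxy)phenyl]ethyl}-4-methoxyphenol
Conditions: H2 (1 atm), Pd/C, EtOAc, Et3N (trace), rt
Reagents that add atoms: none
Why: Catalytic hydrogenation over Pd/C saturates the stilbene double bond, while the diaryl ether, the methyl ethers and, in the non-acidic medium, the dioxolane are not hydrogenolyzed.

Step 7
Reactants: 10 2-{2-[4-(5-(1,3-dioxolan-2-yl)-2-methoxyphenoxy)phenyl]ethyl}-4-methoxyphenol
Product: 11 2-{2-[4-(5-(1,3-dioxolan-2-yl)-2-methoxyphenoxy)phenyl]ethyl}-4,4-dimethoxycyclohexa-2,5-dien-1-one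
Conditions: PhI(OAc)2, MeOH, 0 °C; then aq. NaHCO3
Reagents that add atoms: methanol, CO
Why: Oxidative dearomatization of a para-methoxyphenol by PhI(OAc)2 (a trivalent iodine oxidant) in methanol gives the quinone monoketal by capture at the methoxy-bearing para carbon, so the arm ends up ortho to the new carbonyl.

Step 8
Reactants: 12 4-bromo-3-hydroxybenzaldehyde
Product: 13 2-bromo-5-(1,3-dioxolan-2-yl)phenol
Conditions: HOCH2CH2OH, TsOH·H2O (cat.), toluene, reflux (Dean–Stark)
Reagents that add atoms: ethylene glycol, OCCO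
Why: Acid-catalyzed acetalization protects the aldehyde against the organolithium chemistry of step 9 in a form that the acid of step 10 removes again.

Step 9
Reactants: 13 2-bromo-5-(1,3-dioxolan-2-yl)phenol; 11 2-{2-[4-(5-(1,3-dioxolan-2-yl)-2-methoxyphenoxy)phenyl]ethyl}-4,4-dimethoxycyclohexa-2,5-dien-1-one
Product: 15 rac-1-[4-(1,3-dioxolan-2-yl)-2-hydroxyphenyl]-2-{2-[4-(5-(1,3-dioxolan-2-yl)-2-methoxyphenoxy)phenyl]ethyl}-4,4-dimethoxycyclohexa-2,5-dien-1-ol, via ortho-lithiated lithium phenoxide 14 (not isolated)
Conditions: 13, n-BuLi (1 equiv), THF, −78 °C; t-BuLi (2 equiv), −78 °C; then 11, −78 to −40 °C; H2O quench, neutral work-up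
Reagents that add atoms: none
Why: Phenol deprotonation followed by bromine–lithium exchange gives the ortho-lithiated phenoxide 14, which adds 1,2 to the ketone of the quinone monoketal as aryllithiums generally do (ketal and dioxolanes are inert), forming the C9a–C9b bond and a racemic carbinol center that is erased in step 10.

Step 10
Reactants: 15 rac-1-[4-(1,3-dioxolan-2-yl)-2-hydroxyphenyl]-2-{2-[4-(5-(1,3-dioxolan-2-yl)-2-methoxyphenoxy)phenyl]ethyl}-4,4-dimethoxycyclohexa-2,5-dien-1-ol
Product: 18 7-formyl-1-{2-[4-(5-formyl-2-methoxyphenoxy)phenyl]ethyl}dibenzofuran-3-ol, via p-quinol dienone 16 (not isolated), via cis-fused hydrodibenzofuranone 17 (not isolated)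
Conditions: 2 M aq. HCl, THF, rt, then 50 °C
Reagents that add atoms: water, O
Why: Proposed new method: aqueous acid should strip the dimethyl ketal and both dioxolanes of 15 to give the 4-aryl-4-hydroxycyclohexa-2,5-dienone 16, whose free ortho-phenol adds to the unsubstituted β-carbon of the protonated dienone to give 17; through its dienol tautomer 17 is the C4a–C9b hydrate of the dibenzofuranol, so acid-catalyzed loss of the tertiary benzylic hydroxyl together with the C4a hydrogen, followed by enolization, should deliver aromatic 18. The closest known reaction types are the hydrolysis of aryllithium–quinone monoketal adducts to p-quinols, the intramolecular phenol oxa-Michael addition to cyclohexadienones that gives hydrodibenzofuranones, and the acid-catalyzed dehydration of arene hydrates and quinols to arenes; only their union in one flask is untested. The furan ring closes in the 5-exo-trig mode with formation of the O5–C4a bond. The two stereocenters of 17 (cis fusion enforced by the five-membered ring) and the carbinol center of 15 vanish on aromatization, so no stereocontrol is required. The step needs regioselectivity between the two enone β-carbons, and the substrate secures it: the arm-bearing β-carbon is hindered and its adduct has no hydrogen to lose and can only revert, whereas the adduct at the unsubstituted carbon is drained irreversibly by aromatization.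

Step 11
Reactants: 18 7-formyl-1-{2-[4-(5-formyl-2-methoxyphenoxy)phenyl]ethyl}dibenzofuran-3-ol
Product: 19 7-formyl-1-{2-[4-(5-formyl-2-methoxyphenoxy)phenyl]ethyl}-3-methoxydibenzofuran
Conditions: MeI, K2CO3, DMF, rt
Reagents that add atoms: iodomethane, CI
Why: Williamson methylation of the phenoxide protects the C3 hydroxyl so that no acidic proton interferes with the low-valent titanium of step 12, and the two aldehydes are unaffected by this weak base.

Step 12
Reactants: 19 7-formyl-1-{2-[4-(5-formyl-2-methoxyphenoxy)phenyl]ethyl}-3-methoxydibenzofuran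
Product: 20 di-O-methyl didehydroasterelin A (18-membered macrocyclic stilbene with CH=CH between C7 and ring C; alkene geometry undefined)
Conditions: TiCl4, Zn, pyridine, THF, reflux; slow syringe-pump addition of 19 (high dilution)
Reagents that add atoms: none
Why: McMurry coupling, in which low-valent titanium made from TiCl4 and Zn joins the two aryl aldehydes through a titanium pinacolate that is deoxygenated to the alkene, is an established closure for bis(bibenzyl) macrocycles and is favored over oligomerization by slow addition at high dilution.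

Step 13
Reactants: 20 di-O-methyl didehydroasterelin A
Product: 21 asterelin A di-O-methyl ether
Conditions: H2 (1 atm), Pd/C, EtOAc/THF, rt
Reagents that add atoms: none
Why: Catalytic hydrogenation of the stilbene double bond gives the second ethano bridge from either alkene isomer without affecting the aryl ethers or the dibenzofuran.

Step 14
Reactants: 21 asterelin A di-O-methyl ether
Product: 22 asterelin A
Conditions: BBr3, CH2Cl2, −78 °C to rt; then H2O
Reagents that add atoms: none
Why: BBr3 demethylation cleaves both aryl methyl ethers by bromide attack on the methyl carbon of the boron-complexed ethers, whereas the diaryl ether and the dibenzofuran oxygen carry no alkyl carbon and survive.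

**Compound list**

1 | 3-hydroxy-4-methoxybenzaldehyde (isovanillin) | COc1ccc(C=O)cc1O | starting material
2 | 5-(1,3-dioxolan-2-yl)-2-methoxyphenol | COc1ccc(C2OCCO2)cc1O | intermediate
3 | 4-fluorobenzaldehyde | O=Cc1ccc(F)cc1 | starting material
4 | 4-[5-(1,3-dioxolan-2-yl)-2-methoxyphenoxy]benzaldehyde | COc1ccc(C2OCCO2)cc1Oc1ccc(C=O)cc1 | intermediate
5 | 2-hydroxy-5-methoxybenzaldehyde | COc1ccc(O)c(C=O)c1 | starting material
6 | 2-(hydroxymethyl)-4-methoxyphenol | COc1ccc(O)c(CO)c1 | intermediate
7 | [(2-hydroxy-5-methoxyphenyl)methyl]triphenylphosphonium bromide | COc1ccc(O)c(C[P+](c2ccccc2)(c2ccccc2)c2ccccc2)c1.[Br-] | intermediate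
8 | potassium 4-methoxy-2-[(triphenylphosphoranylidene)methyl]phenolate (phenoxide ylide, formed in the flask) | [K+].[O-]c1ccc(OC)cc1C=P(c1ccccc1)(c1ccccc1)c1ccccc1 | intermediate
9 | 2-{2-[4-(5-(1,3-dioxolan-2-yl)-2-methoxyphenoxy)phenyl]ethenyl}-4-methoxyphenol (E/Z mixture, geometry undefined) | COc1ccc(O)c(C=Cc2ccc(Oc3cc(C4OCCO4)ccc3OC)cc2)c1 | intermediate
10 | 2-{2-[4-(5-(1,3-dioxolan-2-yl)-2-methoxyphenoxy)phenyl]ethyl}-4-methoxyphenol | COc1ccc(O)c(CCc2ccc(Oc3cc(C4OCCO4)ccc3OC)cc2)c1 | intermediate
11 | 2-{2-[4-(5-(1,3-dioxolan-2-yl)-2-methoxyphenoxy)phenyl]ethyl}-4,4-dimethoxycyclohexa-2,5-dien-1-one | O=C1C=CC(OC)(OC)C=C1CCc1ccc(Oc2cc(C3OCCO3)ccc2OC)cc1 | intermediate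
12 | 4-bromo-3-hydroxybenzaldehyde | O=Cc1ccc(Br)c(O)c1 | starting material
13 | 2-bromo-5-(1,3-dioxolan-2-yl)phenol | Oc1cc(C2OCCO2)ccc1Br | intermediate
14 | lithium 5-(1,3-dioxolan-2-yl)-2-lithiophenolate (formed in the flask) | [Li]Oc1cc(C2OCCO2)ccc1[Li] | intermediate
15 | rac-1-[4-(1,3-dioxolan-2-yl)-2-hydroxyphenyl]-2-{2-[4-(5-(1,3-dioxolan-2-yl)-2-methoxyphenoxy)phenyl]ethyl}-4,4-dimethoxycyclohexa-2,5-dien-1-ol (racemic carbinol center) | Oc1cc(C2OCCO2)ccc1C1(O)C=CC(OC)(OC)C=C1CCc1ccc(Oc2cc(C3OCCO3)ccc2OC)cc1 | intermediate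
16 | rac-4-(4-formyl-2-hydroxyphenyl)-3-{2-[4-(5-formyl-2-methoxyphenoxy)phenyl]ethyl}-4-hydroxycyclohexa-2,5-dien-1-one (formed in the flask) | Oc1cc(C=O)ccc1C1(O)C=CC(=O)C=C1CCc1ccc(Oc2cc(C=O)ccc2OC)cc1 | intermediate
17 | cis-9b-hydroxy-1-{2-[4-(5-formyl-2-methoxyphenoxy)phenyl]ethyl}-3-oxo-3,4,4a,9b-tetrahydrodibenzofuran-7-carbaldehyde (racemic; 4a-H and 9b-OH on the same face; one enantiomer drawn; formed in the flask) | O=C1C=C(CCc4ccc(Oc5cc(C=O)ccc5OC)cc4)[C@]2(O)c3ccc(C=O)cc3O[C@@H]2C1 | intermediate
18 | 7-formyl-1-{2-[4-(5-formyl-2-methoxyphenoxy)phenyl]ethyl}dibenzofuran-3-ol | Oc1cc(CCc2ccc(Oc3cc(C=O)ccc3OC)cc2)c2c(c1)oc1cc(C=O)ccc12 | intermediate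
19 | 7-formyl-1-{2-[4-(5-formyl-2-methoxyphenoxy)phenyl]ethyl}-3-methoxydibenzofuran | COc1cc(CCc2ccc(Oc3cc(C=O)ccc3OC)cc2)c2c(c1)oc1cc(C=O)ccc12 | intermediate
20 | di-O-methyl didehydroasterelin A (macrocyclic stilbene, CH=CH between C7 and ring C; geometry undefined) | COc1cc2c3c(c1)oc1cc(ccc13)C=Cc1ccc(OC)c(c1)Oc1ccc(cc1)CC2 | intermediate
21 | asterelin A di-O-methyl ether | COc1cc2c3c(c1)oc1cc(ccc13)CCc1ccc(OC)c(c1)Oc1ccc(cc1)CC2 | intermediate
22 | asterelin A | Oc1cc2c3c(c1)oc1cc(ccc13)CCc1ccc(O)c(c1)Oc1ccc(cc1)CC2 | target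

**Step count and risks**

Total steps: 14. Longest linear sequence: 11 steps (1, 2, 5, 6, 7, 9, 10, 11, 12, 13, 14).

Step 10 (carries the proposed new method). The sequence may stall at the hydrated stage, because ionization of the tertiary hydroxyl is slowed once ring B carries a free formyl group. The p-quinol may also be diverted by dienone–phenol rearrangement before the phenol adds. The fallback builds the dibenzofuran by cross-coupling and C–H etherification, all of known type. It sets out from 10, which Tf2O and pyridine in CH2Cl2 convert into the aryl triflate F1. Bromophenol 13 is turned by Miyaura borylation (B2pin2, PdCl2(dppf), KOAc, dioxane, 80 °C) into the pinacol boronate F2. Suzuki–Miyaura coupling of F1 and F2 (Pd(OAc)2, SPhos, K3PO4, toluene/H2O, 90 °C) forms the C9a–C9b bond and gives the biaryl phenol F3. Phenol-directed C–H activation/C–O cyclization (Pd(OAc)2, 1,3-bis(2,6-diisopropylphenyl)imidazol-2-ylidene, sodium mesitylenecarboxylate, K2CO3, 4,5-diazafluoren-9-one, air, mesitylene, 120 °C) closes O5–C4a at the only free ortho position of ring A and gives the bis-dioxolane methoxydibenzofuran F4. Aqueous HCl in THF then removes both dioxolanes, and the route is rejoined at 19.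

Step 12. The rigid, planar dibenzofuran makes the 18-membered ring strained, so intermolecular coupling to oligomers or arrest at the pinacol stage may outrun ring closure. The fallback sets out from 19 and forms the sp3–sp3 bond directly. NaBH4 in MeOH/THF reduces both aldehydes to the bis(hydroxymethyl) compound F5, and PBr3 in CH2Cl2 at 0 °C gives the bis(bromomethyl) compound F6. An intramolecular Wurtz coupling (Na, tetraphenylethene, THF, high dilution), as used for other macrocyclic bis(bibenzyls), then closes the ring and rejoins the route at 21 without passing through the alkene.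

Step 9. The aggregated dilithio species may be too poorly soluble or too weakly nucleophilic for complete addition to the hindered ketone, and electron transfer or conjugate addition could then compete. The fallback masks the phenol and sets out from 13, which MOMCl and i-Pr2NEt in CH2Cl2 convert into the methoxymethyl ether F7. Bromine–lithium exchange with n-BuLi (THF, −78 °C) gives a chelation-stabilized monolithium reagent that adds to 11 to give the MOM-protected quinol ketal F8. The aqueous HCl treatment of step 10 also cleaves the methoxymethyl acetal, so the route is rejoined at 18.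

**Further compounds**

F1 | step 10 | 2-{2-[4-(5-(1,3-dioxolan-2-yl)-2-methoxyphenoxy)phenyl]ethyl}-4-methoxyphenyl trifluoromethanesulfonate | COc1ccc(OS(=O)(=O)C(F)(F)F)c(CCc2ccc(Oc3cc(C4OCCO4)ccc3OC)cc2)c1
F2 | step 10 | 5-(1,3-dioxolan-2-yl)-2-(4,4,5,5-tetramethyl-1,3,2-dioxaborolan-2-yl)phenol | Oc1cc(C2OCCO2)ccc1B1OC(C)(C)C(C)(C)O1
F3 | step 10 | 4-(1,3-dioxolan-2-yl)-2'-{2-[4-(5-(1,3-dioxolan-2-yl)-2-methoxyphenoxy)phenyl]ethyl}-4'-methoxybiphenyl-2-ol | COc1ccc(-c2ccc(C3OCCO3)cc2O)c(CCc2ccc(Oc3cc(C4OCCO4)ccc3OC)cc2)c1
F4 | step 10 | 7-(1,3-dioxolan-2-yl)-1-{2-[4-(5-(1,3-dioxolan-2-yl)-2-methoxyphenoxy)phenyl]ethyl}-3-methoxydibenzofuran | COc1cc(CCc2ccc(Oc3cc(C4OCCO4)ccc3OC)cc2)c2c(c1)oc1cc(C3OCCO3)ccc12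
F5 | step 12 | 7-(hydroxymethyl)-1-{2-[4-(5-(hydroxymethyl)-2-methoxyphenoxy)phenyl]ethyl}-3-methoxydibenzofuran | COc1cc(CCc2ccc(Oc3cc(CO)ccc3OC)cc2)c2c(c1)oc1cc(CO)ccc12
F6 | step 12 | 7-(bromomethyl)-1-{2-[4-(5-(bromomethyl)-2-methoxyphenoxy)phenyl]ethyl}-3-methoxydibenzofuran | COc1cc(CCc2ccc(Oc3cc(CBr)ccc3OC)cc2)c2c(c1)oc1cc(CBr)ccc12
F7 | step 9 | 2-[4-bromo-3-(methoxymethoxy)phenyl]-1,3-dioxolane | COCOc1cc(C2OCCO2)ccc1Br
F8 | step 9 | rac-1-[4-(1,3-dioxolan-2-yl)-2-(methoxymethoxy)phenyl]-2-{2-[4-(5-(1,3-dioxolan-2-yl)-2-methoxyphenoxy)phenyl]ethyl}-4,4-dimethoxycyclohexa-2,5-dien-1-ol | COCOc1cc(C2OCCO2)ccc1C1(O)C=CC(OC)(OC)C=C1CCc1ccc(Oc2cc(C3OCCO3)ccc2OC)cc1
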